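Ring A is read as a latent 2-methylcyclohexane-1,3-dione: C10 carries the methyl and the aryl precursor of ring C, and the two carbonyls are C1 and C5. The C5–C6 bond is made by a carbene-catalysed intramolecular crossed benzoin reaction in which the C6 aldehyde, tethered through the C8=C9 arene bond, attacks one of the two enantiotopic carbonyls. This single operation closes ring B, sets the C10 quaternary centre by catalyst control and leaves C1 and C6 as ketones; every other stereocentre is then relayed from C10. The precursor is an achiral aryl dione bearing a CH2CHO group; Birch chemistry later converts the anisole into the bicyclo[3.2.1]octene.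

Key step: step 3

Remark on numbering: C1–C5 and C10 form ring A, C5–C10 ring B, C8, C9 and C11–C14 ring C; C15–C16 is the two-carbon bridge from C11 to C13, C17 the exocyclic methylene carbon, C20 the methyl on C10; α is the face of C20, β the opposite face; tricyclic intermediates are named on the podocarpane skeleton with these locants.

Remark on assumptions: (2-formyl-5-methoxyphenyl)boronic acid is taken to be a catalogue compound; the sense of induction of the triazolium catalyst with this aryl-tethered dione is assumed by analogy with alkyl-tethered diones, and the antipodal precatalyst is equally accessible if the sense is the opposite.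

Step 1
Reactants: 1 2-methylcyclohexane-1,3-dione; 2 (2-formyl-5-methoxyphenyl)boronic acid
Product: 4 2-(2-formyl-5-methoxyphenyl)-2-methylcyclohexane-1,3-dione, via aryllead triacetate 3 (not isolated)
Conditions: Pb(OAc)4, Hg(OAc)2 (10 mol %), CHCl3, 40 °C; then 1, pyridine, 60 °C
Reagents that add atoms: none
Why: Boron-to-lead exchange gives an aryllead triacetate that arylates the dione at carbon by ligand coupling (Pinhey arylation), which creates the quaternary C10 of an achiral, mirror-symmetric dione.

Step 2
Reactants: 4 2-(2-formyl-5-methoxyphenyl)-2-methylcyclohexane-1,3-dione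
Product: 6 2-[5-methoxy-2-(2-oxoethyl)phenyl]-2-methylcyclohexane-1,3-dione, via enol ether 5 (not isolated)
Conditions: Ph3P(CH2OMe)Cl, KOt-Bu, THF, 0 °C; then 2 M HCl, THF, rt
Reagents that add atoms: (methoxymethyl)triphenylphosphonium chloride, COC[P+](c1ccccc1)(c1ccccc1)c1ccccc1.[Cl-]; water, O
Why: Wittig methoxymethylenation of the aryl aldehyde (the two ketones flank a quaternary carbon and should react far more slowly) followed by enol ether hydrolysis gives the homologated aldehyde whose carbonyl carbon is C6.

Step 3
Reactants: 6 2-[5-methoxy-2-(2-oxoethyl)phenyl]-2-methylcyclohexane-1,3-dione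
Product: 7 tricyclic ketol 5α-hydroxy-12-methoxy-18,19-dinorpodocarpa-8,11,13-triene-1,6-dione
Conditions: (5aR,10bS)-2-(pentafluorophenyl)-5a,10b-dihydro-4H,6H-indeno[2,1-b][1,2,4]triazolo[4,3-d][1,4]oxazin-2-ium tetrafluoroborate (15 mol %), Et3N (15 mol %), toluene, 25 °C
Reagents that add atoms: none
Why: The triazolylidene adds to the C6 aldehyde and a proton shift gives the Breslow intermediate, an acyl-anion equivalent that adds to one ring carbonyl and then expels the carbene. The closest known reaction type is the carbene-catalysed intramolecular crossed benzoin reaction used to desymmetrise 2,2-disubstituted cyclic 1,3-diketones that carry a tethered aldehyde. Ring B closes by 6-exo-trig attack of C6 on the C5 carbonyl, the tether being held cis by the C8=C9 arene bond. The quaternary C10 stereocentre is set by the catalyst, which selects between the two enantiotopic carbonyl groups, and the C5 carbinol follows from C10 because the short tether delivers C6 on its own face (hydroxyl cis to C20); C5 is erased again in step 4. The step needs chemoselectivity for benzoin over aldol addition of the enolisable arylacetaldehyde and over homo-benzoin dimerisation, which the weakly basic N-pentafluorophenyl carbene, the catalytic amount of a mild amine base and the fast six-membered closure onto an activated diketone carbonyl should secure.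

Step 4
Reactants: 7 tricyclic ketol 5α-hydroxy-12-methoxy-18,19-dinorpodocarpa-8,11,13-triene-1,6-dione
Product: 8 enedione 12-methoxy-18,19-dinorpodocarpa-4,8,11,13-tetraene-1,6-dione
Conditions: Martin sulfurane Ph2S[OC(CF3)2Ph]2, CH2Cl2, 0 °C to rt
Reagents that add atoms: none
Why: Sulfurane dehydration of the tertiary carbinol can only take a hydrogen from C4 (C10 is quaternary, C6 is the carbonyl carbon), so the C4=C5 enone forms and the C5 stereocentre is deliberately erased.

Step 5
Reactants: 8 enedione 12-methoxy-18,19-dinorpodocarpa-4,8,11,13-tetraene-1,6-dione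
Product: 9 silyl enol ether 12-methoxy-6-(trimethylsilyloxy)-19-norpodocarpa-5,8,11,13-tetraen-1-one (C4 epimers)
Conditions: Me2CuLi (from CuI and MeLi), Me3SiCl, THF, −78 °C; Et3N, aq. NaHCO3
Reagents that add atoms: lithium dimethylcuprate, [Li+].C[Cu-]C; chlorotrimethylsilane, C[Si](C)(C)Cl
Why: Silyl-chloride-accelerated conjugate addition of the cuprate to the s-cis enone places the first methyl on C4 and traps the C5–C6 enolate regiospecifically; the C4 configuration is irrelevant because C4 becomes trigonal again in step 6.

Step 6
Reactants: 9 silyl enol ether 12-methoxy-6-(trimethylsilyloxy)-19-norpodocarpa-5,8,11,13-tetraen-1-one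
Product: 10 12-methoxy-19-norpodocarpa-4,8,11,13-tetraene-1,6-dione
Conditions: Pd(OAc)2 (10 mol %), O2 (1 atm), DMSO, 50 °C
Reagents that add atoms: none
Why: Saegusa–Ito oxidation: the palladium enolate at C5 can only lose the hydrogen on C4, which returns the enone with C4 now carrying a methyl group.

Step 7
Reactants: 10 12-methoxy-19-norpodocarpa-4,8,11,13-tetraene-1,6-dione
Product: 11 12-methoxypodocarpa-8,11,13-triene-1,6-dione (5β-H)
Conditions: Me2CuLi (from CuI and MeLi), BF3·OEt2, Et2O, −78 to −30 °C; aq. NH4Cl; then NaOMe, MeOH, rt
Reagents that add atoms: lithium dimethylcuprate, [Li+].C[Cu-]C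
Why: A second, Lewis-acid-assisted cuprate conjugate addition (as for pulegone-type β,β-disubstituted s-cis enones) completes the C4 gem-dimethyl group, and equilibrating protonation at C5 should give the more stable trans ring fusion (H5 β, anti to C20).

Step 8
Reactants: 11 12-methoxypodocarpa-8,11,13-triene-1,6-dione
Product: 12 12-methoxypodocarpa-8,11,13-triene-1α,6α-diol
Conditions: NaBH4, MeOH, 0 °C
Reagents that add atoms: none
Why: Hydride reduction of both ketones: at C6 the axial methyls on C4 and C10 block the α face, so hydride enters from β and gives the axial 6α-alcohol; at C1 the axial C20 methyl hinders equatorial attack, so axial attack from β should give the equatorial 1α-alcohol.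

Step 9
Reactants: 12 12-methoxypodocarpa-8,11,13-triene-1α,6α-diol
Product: 14 1α,6α-dihydroxypodocarp-8-en-12-one, via dienol ether 13 (not isolated)
Conditions: Li, NH3 (l), THF, t-BuOH, −78 to −33 °C; then (CO2H)2, MeOH/H2O, rt
Reagents that add atoms: water, O
Why: Birch reduction of the 3,4-dialkylanisole keeps the tetrasubstituted C8=C9 bond and the C12 enol ether (as with steroidal anisoles), and mild acid hydrolysis gives the β,γ-unsaturated ketone without conjugation.

Step 10
Reactants: 14 1α,6α-dihydroxypodocarp-8-en-12-one
Product: 15 1α,6α-dihydroxy-11β-(prop-2-yn-1-yl)podocarp-8-en-12-one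
Conditions: LiN(i-Pr)2 (3.1 equiv), THF, −78 to 0 °C; then propargyl bromide, −78 to −20 °C
Reagents that add atoms: propargyl bromide, C#CCBr
Why: The extended dienolate (C12 enolate conjugated with C8=C9) is alkylated at its α-carbon C11 (deconjugative alkylation) from the β face, away from the axial C20 methyl, which sets C11; the hindered lithium alkoxides should not compete.

Step 11
Reactants: 15 1α,6α-dihydroxy-11β-(prop-2-yn-1-yl)podocarp-8-en-12-one
Product: 16 bridged methylene ketone (C15H2–C16(=C17H2) bridge from C11 to C13 on the β face of 1α,6α-dihydroxypodocarp-8-en-12-one)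
Conditions: pyrrolidine (20 mol %), Cu(OTf)2 (5 mol %), PPh3 (20 mol %), MeOH, 40 °C
Reagents that add atoms: none
Why: Cooperative enamine/copper Conia-ene-type carbocyclisation: the less substituted enamine (C12=C13) attacks the copper-activated alkyne 5-exo-dig at C16 on the β face where the propargyl arm sits, which closes the bicyclo[3.2.1]octene, sets C13 through the bridge and leaves the exocyclic methylene.

Step 12
Reactants: 16 bridged methylene ketone
Product: 17 1-acetate of 16
Conditions: Ac2O, pyridine, DMAP (5 mol %), CH2Cl2, 0 °C to rt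
Reagents that add atoms: acetic anhydride, CC(=O)OC(C)=O
Why: Acylation should discriminate the equatorial C1 hydroxyl from the C6 hydroxyl, which is axial and flanked by the axial methyls on C4 and C10.

Step 13
Reactants: 17 1-acetate of 16
Product: 18 12-alcohol of 17 (hydroxyl on the side of the C15–C16 bridge)
Conditions: SmI2, THF/H2O, 0 °C
Reagents that add atoms: none
Why: Electron-transfer reduction of the ketone: the samarium-bound oxygen of the ketyl should take the less crowded position on the side of the C15–C16 bridge before carbon is protonated, giving the more stable 12-alcohol with its hydrogen under ring C; the acetate is inert to SmI2 without amine additives.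

Step 14
Reactants: 18 12-alcohol of 17
Product: 19 15-hydroxy derivative of 18 (C15 epimers)
Conditions: SeO2 (0.5 equiv), t-BuOOH, CH2Cl2, rt
Reagents that add atoms: selenium dioxide, O=[Se]=O; tert-butyl hydroperoxide, CC(C)(C)OO
Why: Selenium dioxide allylic oxidation (ene reaction, then [2,3]-shift) at the accessible 1,1-disubstituted alkene; only C15 can lose hydrogen because the other allylic carbon C13 is a bridgehead, and the hindered C8=C9 bond should not be engaged.

Step 15
Reactants: 19 15-hydroxy derivative of 18
Product: 20 CNP0149338.1 (target)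
Conditions: MnO2, CH2Cl2, rt
Reagents that add atoms: none
Why: MnO2 oxidises only the allylic C15 carbinol to the α-methylene ketone and leaves the C6 and C12 hydroxyls untouched, so both C15 epimers converge on the target.

Compound list

1 | 2-methylcyclohexane-1,3-dione | CC1C(=O)CCCC1=O | starting material
2 | (2-formyl-5-methoxyphenyl)boronic acid | COc1ccc(C=O)c(B(O)O)c1 | starting material
3 | (2-formyl-5-methoxyphenyl)lead triacetate | COc1ccc(C=O)c(c1)[Pb](OC(C)=O)(OC(C)=O)OC(C)=O | intermediate (not isolated)
4 | 2-(2-formyl-5-methoxyphenyl)-2-methylcyclohexane-1,3-dione (achiral) | COc1ccc(C=O)c(c1)C1(C)C(=O)CCCC1=O | intermediate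
5 | 2-[5-methoxy-2-(2-methoxyethenyl)phenyl]-2-methylcyclohexane-1,3-dione (E/Z mixture) | COC=Cc1ccc(OC)cc1C1(C)C(=O)CCCC1=O | intermediate (not isolated)
6 | 2-[5-methoxy-2-(2-oxoethyl)phenyl]-2-methylcyclohexane-1,3-dione (achiral) | O=CCc1ccc(OC)cc1C1(C)C(=O)CCCC1=O | intermediate
7 | tricyclic ketol 5α-hydroxy-12-methoxy-18,19-dinorpodocarpa-8,11,13-triene-1,6-dione (C5 hydroxyl cis to the C20 methyl) | COc1ccc2c(c1)[C@]3(C)C(=O)CCC[C@]3(O)C(=O)C2 | intermediate
8 | enedione 12-methoxy-18,19-dinorpodocarpa-4,8,11,13-tetraene-1,6-dione | COc1ccc2c(c1)[C@]3(C)C(=O)CCC=C3C(=O)C2 | intermediate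
9 | silyl enol ether 12-methoxy-6-(trimethylsilyloxy)-19-norpodocarpa-5,8,11,13-tetraen-1-one (one methyl on C4, both C4 epimers) | COc1ccc2c(c1)[C@]3(C)C(=O)CCC(C)C3=C(O[Si](C)(C)C)C2 | intermediate
10 | 12-methoxy-19-norpodocarpa-4,8,11,13-tetraene-1,6-dione (methyl on the enone β-carbon C4) | COc1ccc2c(c1)[C@]3(C)C(=O)CCC(C)=C3C(=O)C2 | intermediate
11 | 12-methoxypodocarpa-8,11,13-triene-1,6-dione (5β-H, trans-fused) | COc1ccc2c(c1)[C@]3(C)C(=O)CCC(C)(C)[C@H]3C(=O)C2 | intermediate
12 | 12-methoxypodocarpa-8,11,13-triene-1α,6α-diol | COc1ccc2c(c1)[C@]3(C)[C@@H](O)CCC(C)(C)[C@H]3[C@@H](O)C2 | intermediate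
13 | dienol ether 12-methoxypodocarpa-8,12-diene-1α,6α-diol | COC1=CCC2=C(C1)[C@]3(C)[C@@H](O)CCC(C)(C)[C@H]3[C@@H](O)C2 | intermediate (not isolated)
14 | 1α,6α-dihydroxypodocarp-8-en-12-one | O=C1CCC2=C(C1)[C@]3(C)[C@@H](O)CCC(C)(C)[C@H]3[C@@H](O)C2 | intermediate
15 | 1α,6α-dihydroxy-11β-(prop-2-yn-1-yl)podocarp-8-en-12-one | O=C1CCC2=C([C@H]1CC#C)[C@]3(C)[C@@H](O)CCC(C)(C)[C@H]3[C@@H](O)C2 | intermediate
16 | bridged methylene ketone: C15H2–C16(=C17H2) bridge from C11 to C13 on the β face, C12 ketone as one-carbon bridge, 1α,6α-diol | C=C1C[C@@H]2C3=C(C[C@H]1C2=O)C[C@H](O)[C@@H]1C(C)(C)CC[C@H](O)[C@@]31C | intermediate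
17 | 1-acetate of 16 | C=C1C[C@@H]2C3=C(C[C@H]1C2=O)C[C@H](O)[C@@H]1C(C)(C)CC[C@H](OC(C)=O)[C@@]31C | intermediate
18 | 12-alcohol of 17 (hydroxyl on the side of the C15–C16 bridge, as in the target) | C=C1C[C@@H]2C3=C(C[C@H]1[C@@H]2O)C[C@H](O)[C@@H]1C(C)(C)CC[C@H](OC(C)=O)[C@@]31C | intermediate
19 | 15-hydroxy derivative of 18 (C15 epimers, configuration inconsequential) | C=C1C(O)[C@@H]2C3=C(C[C@H]1[C@@H]2O)C[C@H](O)[C@@H]1C(C)(C)CC[C@H](OC(C)=O)[C@@]31C | intermediate
20 | CNP0149338.1: 1α-acetoxy-6α,12-dihydroxy-15-oxo-16-methylene compound with C8=C9 | C=C1C(=O)[C@@H]2C3=C(C[C@H]1[C@@H]2O)C[C@H](O)[C@@H]1C(C)(C)CC[C@H](OC(C)=O)[C@@]31C | target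

Total step count: 15. Longest linear sequence: 15 steps.

Steps most likely to fail

Step 3. The arylacetaldehyde may enolise and add through C7 to a ring carbonyl (aldol closure of a five-membered ring) faster than the carbene forms the Breslow intermediate, or the carbene may distinguish the two enantiotopic carbonyls poorly. The fallback sets out from 5, which is isolated, and comes back at 7. One of the two enantiotopic carbonyls of 5 is reduced under oxazaborolidine catalysis (Me-CBS catalyst, catecholborane, toluene, −78 °C), which fixes C10 and gives the hydroxy ketone enol ether F1; the configuration of its carbinol does not matter. Hydrolysis (oxalic acid, wet THF) gives the hydroxy keto aldehyde F2. SmI2 (THF, t-BuOH, −78 °C) then joins C5 and C6 by ketyl pinacol coupling onto the only remaining ketone and gives the cis-5,6-diol, the triol F3. Swern oxidation of the two secondary carbinols at C1 and C6 returns ketol 7; the C5 configuration is not critical because C5 becomes trigonal in step 4.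

Step 11. Condensation of pyrrolidine with the hindered ketone may be slow, so that amine-induced migration of the C8=C9 bond into conjugation or simple alkyne hydration takes over. The fallback sets out from 14 and comes back at 16. The dienolate of 14 is alkylated with 2,3-dibromopropene instead of propargyl bromide, giving the 11β-(2-bromoallyl) ketone F4. The bridge is then closed by intramolecular coupling of the C13 potassium enolate with the vinyl bromide under zerovalent palladium catalysis (Pd(PPh3)4, KOt-Bu, THF, 50 °C), an enolate alkenylation that delivers 16 directly.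

Step 13. Protonation of the samarium ketyl may show poor facial selectivity at C12. The fallback sets out from 17 and comes back at 19. Ketone 17 is first oxidised with SeO2/t-BuOOH to the 15-hydroxy ketone F5, expected with the hydroxyl on the face of C15 turned toward C12. Silylation (t-BuMe2SiCl, imidazole, DMF; the hindered C6 hydroxyl should not react) gives the silyl ether F6, whose bulky silyloxy group shields the bridge-side face of the C12 carbonyl. Hydride (LiAlH(Ot-Bu)3, THF, −40 °C) should then enter from the C8=C9 side and give the 12-alcohol F7 with the required configuration. HF·pyridine removes the silyl group and gives 19.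

Further compounds

F1 | step 3 | 3-hydroxy-2-[5-methoxy-2-(2-methoxyethenyl)phenyl]-2-methylcyclohexan-1-one (C10 as in 7; carbinol configuration immaterial) | COC=Cc1ccc(OC)cc1[C@]1(C)C(O)CCCC1=O
F2 | step 3 | 2-[2-(6-hydroxy-1-methyl-2-oxocyclohexyl)-4-methoxyphenyl]acetaldehyde (C10 as in 7) | O=CCc1ccc(OC)cc1[C@]1(C)C(O)CCCC1=O
F3 | step 3 | 12-methoxy-18,19-dinorpodocarpa-8,11,13-triene-1,5α,6α-triol (C1 configuration immaterial) | COc1ccc2c(c1)[C@]3(C)C(O)CCC[C@]3(O)[C@@H](O)C2
F4 | step 11 | 11β-(2-bromoprop-2-en-1-yl)-1α,6α-dihydroxypodocarp-8-en-12-one | O=C1CCC2=C([C@H]1CC(Br)=C)[C@]3(C)[C@@H](O)CCC(C)(C)[C@H]3[C@@H](O)C2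
F5 | step 13 | 15-hydroxy derivative of 17 (hydroxyl on the face of C15 turned toward C12) | C=C1[C@@H](O)[C@@H]2C3=C(C[C@H]1C2=O)C[C@H](O)[C@@H]1C(C)(C)CC[C@H](OC(C)=O)[C@@]31C
F6 | step 13 | 15-O-tert-butyldimethylsilyl ether of F5 | C=C1[C@@H](O[Si](C)(C)C(C)(C)C)[C@@H]2C3=C(C[C@H]1C2=O)C[C@H](O)[C@@H]1C(C)(C)CC[C@H](OC(C)=O)[C@@]31C
F7 | step 13 | 12-alcohol of F6 (C12 configured as in 18) | C=C1[C@@H](O[Si](C)(C)C(C)(C)C)[C@@H]2C3=C(C[C@H]1[C@@H]2O)C[C@H](O)[C@@H]1C(C)(C)CC[C@H](OC(C)=O)[C@@]31C
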